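**Plan**

1. Numbering is that of benzofuran, with C1' and C2' for the side chain. The retrosynthesis first cuts C1'–H (ketone reduction), C5–C1' (acyl transfer from a lactate thioester to a C5 boronic acid), C5–B and the C7 O–CH3 bond, leaving a 2-aryl-3-methyl-2,3-dihydrobenzofuran-7-ol.
2. In that phenol the C7 oxygen sits on ring A ortho to the ring-fusion carbon C7a that carries O1. A furan joined through C3–C2–O1 to an ethynyl ether delivers exactly this 7-oxygenated dihydrobenzofuran, so C3a–C7a, C6–C7 and C7–O are cut together and rings A and B open to a furyl ynol ether.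
3. The ynol ether is cut at O–C(sp) to a 1-aryl-2-furylpropan-1-ol and trichloroethylene, the alcohol at its C–O and C–H bonds to an (E)-alkene, and the alkene at C=C to 2-acetylfuran and a benzylic phosphonate.
4. Forward: olefination, hydroboration and ynol ether formation; one gold-catalysed operation then closes ring B and builds ring A from the furan; O-methylation, C5 borylation, acylation, desilylation and reduction attach the side chain last.
5. Stereochemistry: C2 and C3 come from syn addition of a pinene-derived chiral borane to the (E)-alkene, C2' from ethyl (S)-lactate, and C1' from chelation-controlled hydride delivery anti to the C2' methyl group.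

Key step: step 5

Remark: the alkene face chosen by IpcBH2 on this acyclic substrate is assigned by analogy with 1-phenylcyclopentene (furyl in the place of phenyl), which calls for the borane from (−)-α-pinene; the assignment would be checked on the alcohol (MTPA esters) before going on.

**Route**

Step 1
Reactants: 1 2-acetylfuran; 2 diethyl (3,4-dimethoxybenzyl)phosphonate
Product: 3 2-[(E)-1-(3,4-dimethoxyphenyl)prop-1-en-2-yl]furan
Conditions: NaH, 15-crown-5 (cat.), THF, 0 °C → rt
Reagents that add atoms: none
Why: Horner–Wadsworth–Emmons olefination of the methyl ketone by the benzylic phosphonate anion should favour the (E)-alkene with the two aromatic groups trans, and the minor (Z)-isomer is removed by chromatography or crystallisation because it would lead to the wrong diastereomer in step 2.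

Step 2
Reactants: 3 2-[(E)-1-(3,4-dimethoxyphenyl)prop-1-en-2-yl]furan
Product: 5 (1S,2R)-1-(3,4-dimethoxyphenyl)-2-(furan-2-yl)propan-1-ol, via dialkylborane 4 (not isolated)
Conditions: IpcBH2 [from (−)-α-pinene], THF, −25 °C; then NaOH, H2O2, 0 °C → rt
Reagents that add atoms: hydrogen peroxide, OO
Why: In this asymmetric hydroboration–oxidation boron adds to the less substituted aryl-bearing carbon and hydrogen to the furyl-bearing carbon in a syn fashion, so the (E)-geometry fixes the relative configuration, the chiral monoalkylborane selects the alkene face and C–B oxidation with retention gives the (1S,2R)-alcohol.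

Step 3
Reactants: 5 (1S,2R)-1-(3,4-dimethoxyphenyl)-2-(furan-2-yl)propan-1-ol; 6 trichloroethylene
Product: 7 2-[(1S,2R)-1-{[(E)-1,2-dichloroethenyl]oxy}-1-(3,4-dimethoxyphenyl)propan-2-yl]furan
Conditions: KH, THF, 0 °C → rt; then 6, −50 °C → rt
Reagents that add atoms: none
Why: In this dichlorovinyl ether synthesis the potassium alkoxide dehydrochlorinates trichloroethylene and adds anti to the dichloroacetylene so formed; only the O–H bond reacts, so both stereocentres are untouched and a stable, purifiable intermediate results.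

Step 4
Reactants: 7 2-[(1S,2R)-1-{[(E)-1,2-dichloroethenyl]oxy}-1-(3,4-dimethoxyphenyl)propan-2-yl]furan
Product: 10 2-[(1S,2R)-1-(3,4-dimethoxyphenyl)-1-(ethynyloxy)propan-2-yl]furan, via chloroalkynyl ether 8 (not isolated), via lithium acetylide 9 (not isolated)
Conditions: n-BuLi (2.5 equiv), THF, −78 → −40 °C; then MeOH, −78 °C
Reagents that add atoms: none
Why: Dehydrochlorination to 8, chlorine–lithium exchange to 9 and protonation complete the trichloroethylene route to terminal ynol ethers; these steps at −78 °C should outpace metalation of the furan, and the product is kept cold and used at once because secondary alkynyl ethers fragment on warming.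

Step 5
Reactants: 10 2-[(1S,2R)-1-(3,4-dimethoxyphenyl)-1-(ethynyloxy)propan-2-yl]furan
Product: 12 (2S,3S)-2-(3,4-dimethoxyphenyl)-3-methyl-2,3-dihydro-1-benzofuran-7-ol, via arene oxide 11 (not isolated)
Conditions: (Ph3P)AuNTf2 (2 mol%), CH2Cl2, 0 °C → rt
Reagents that add atoms: none
Why: Cationic gold polarises the ynol ether so that its oxygen-bearing carbon is attacked by C2 of the tethered furan, a 5-exo-dig closure that forms C3a–C7a and ring B and leaves a cyclopropyl gold carbene. Cleavage of the furan C2–O bond gives a dienal-conjugated gold carbene, the aldehyde oxygen adds to the carbene carbon, and loss of gold gives an oxepine that closes by 6π electrocyclisation to arene oxide 11, forming C6–C7 and ring A. The epoxide opens at C6–O because the resulting cation is delocalised onto C7a and stabilised by O1, so after proton loss the hydroxyl remains on C7. The closest known reaction is the gold-catalysed furan-yne phenol synthesis in its alkynyl ether variant, which gives 2,3-dihydrobenzofuran-7-ols at room temperature. No stereocentre is created: C2 and C3 lie on the tether, take no part in the reorganisation and are carried through unchanged, the C2–O1 bond being the carbinol C–O bond of 5. The step needs the furan, and not the dimethoxyphenyl ring or adventitious water, to capture the activated alkyne: the furan is the stronger π-nucleophile and is placed for five-membered ring closure, the aryl ortho carbon could only close a strained benzo-fused ring, and the reaction is run dry and cold with a non-coordinating counter-ion.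

Step 6
Reactants: 12 (2S,3S)-2-(3,4-dimethoxyphenyl)-3-methyl-2,3-dihydro-1-benzofuran-7-ol
Product: 13 (2S,3S)-2-(3,4-dimethoxyphenyl)-7-methoxy-3-methyl-2,3-dihydro-1-benzofuran
Conditions: MeI, K2CO3, acetone, 50 °C
Reagents that add atoms: iodomethane, CI
Why: Williamson O-methylation of the only acidic site, the C7 phenol, under conditions that leave the benzylic C2–O1 bond alone.

Step 7
Reactants: 13 (2S,3S)-2-(3,4-dimethoxyphenyl)-7-methoxy-3-methyl-2,3-dihydro-1-benzofuran
Product: 15 [(2S,3S)-2-(3,4-dimethoxyphenyl)-7-methoxy-3-methyl-2,3-dihydro-1-benzofuran-5-yl]boronic acid, via pinacol boronate 14 (not isolated)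
Conditions: [Ir(OMe)(cod)]2 (1.5 mol%), dtbpy (3 mol%), B2pin2 (1.0 equiv), THF, 80 °C; then NaIO4, NH4OAc, acetone/H2O, rt
Reagents that add atoms: bis(pinacolato)diboron, CC1(C)OB(OC1(C)C)B1OC(C)(C)C(C)(C)O1; water, O
Why: Iridium-catalysed C–H borylation is governed by sterics and C5–H is the only aromatic C–H of 13 without an ortho substituent (ring A is 1,2,3-trisubstituted and every C–H of the dimethoxyphenyl ring has a neighbour), while periodate cleavage of the released pinacol converts the boronate into the boronic acid in the same flask.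

Step 8
Reactants: 16 ethyl (S)-lactate
Product: 17 ethyl (2S)-2-[(tert-butyldimethylsilyl)oxy]propanoate
Conditions: TBSCl, imidazole, DMF, rt
Reagents that add atoms: tert-butyldimethylsilyl chloride, CC(C)(C)[Si](C)(C)Cl
Why: Standard silylation of a secondary alcohol in which the stereocentre is not involved.

Step 9
Reactants: 17 ethyl (2S)-2-[(tert-butyldimethylsilyl)oxy]propanoate
Product: 18 S-phenyl (2S)-2-[(tert-butyldimethylsilyl)oxy]propanethioate
Conditions: AlMe3, PhSH, CH2Cl2, 0 °C → rt
Reagents that add atoms: thiophenol, Sc1ccccc1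
Why: Ester-to-thioester exchange with the aluminium thiolate formed from AlMe3 and PhSH is a non-basic acyl substitution that should leave the α-stereocentre intact.

Step 10
Reactants: 15 [(2S,3S)-2-(3,4-dimethoxyphenyl)-7-methoxy-3-methyl-2,3-dihydro-1-benzofuran-5-yl]boronic acid; 18 S-phenyl (2S)-2-[(tert-butyldimethylsilyl)oxy]propanethioate
Product: 19 (2S)-2-[(tert-butyldimethylsilyl)oxy]-1-[(2S,3S)-2-(3,4-dimethoxyphenyl)-7-methoxy-3-methyl-2,3-dihydro-1-benzofuran-5-yl]propan-1-one
Conditions: Pd2(dba)3 (2.5 mol%), P(OEt)3 (20 mol%), copper thiophene-2-carboxylate (1.5 equiv), THF, rt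
Reagents that add atoms: none
Why: Liebeskind–Srogl coupling (C–S oxidative addition to zerovalent palladium, copper-carboxylate-assisted transfer of the aryl group from boron, reductive elimination) runs without base and is known to preserve stereocentres next to the thioester carbonyl.

Step 11
Reactants: 19 (2S)-2-[(tert-butyldimethylsilyl)oxy]-1-[(2S,3S)-2-(3,4-dimethoxyphenyl)-7-methoxy-3-methyl-2,3-dihydro-1-benzofuran-5-yl]propan-1-one
Product: 20 (2S)-1-[(2S,3S)-2-(3,4-dimethoxyphenyl)-7-methoxy-3-methyl-2,3-dihydro-1-benzofuran-5-yl]-2-hydroxypropan-1-one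
Conditions: HF·pyridine, pyridine, THF, 0 °C → rt
Reagents that add atoms: none
Why: Fluoride-mediated Si–O cleavage under buffered, weakly acidic conditions should avoid both enolisation of the α-hydroxy ketone and ionisation of the benzylic ether.

Step 12
Reactants: 20 (2S)-1-[(2S,3S)-2-(3,4-dimethoxyphenyl)-7-methoxy-3-methyl-2,3-dihydro-1-benzofuran-5-yl]-2-hydroxypropan-1-one
Product: 21 (1R,2S)-1-[(2S,3S)-2-(3,4-dimethoxyphenyl)-7-methoxy-3-methyl-2,3-dihydro-1-benzofuran-5-yl]propane-1,2-diol
Conditions: Zn(BH4)2, Et2O, −20 → 0 °C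
Reagents that add atoms: none
Why: In this chelation-controlled (Cram-chelate) reduction zinc bridges the carbonyl and α-hydroxyl oxygens and hydride enters the five-membered chelate from the face opposite the C2' methyl group, which sets C1' as R and gives the anti (erythro) diol.

**Compound list**

1 | 2-acetylfuran | CC(=O)c1ccco1 | starting material
2 | diethyl (3,4-dimethoxybenzyl)phosphonate | CCOP(=O)(Cc1ccc(OC)c(OC)c1)OCC | starting material
3 | 2-[(E)-1-(3,4-dimethoxyphenyl)prop-1-en-2-yl]furan | COc1ccc(/C=C(\C)c2ccco2)cc1OC | intermediate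
4 | [(1S,2R)-1-(3,4-dimethoxyphenyl)-2-(furan-2-yl)propyl][(1S,2R,3S,5S)-2,6,6-trimethylbicyclo[3.1.1]heptan-3-yl]borane (dialkylborane, formed in the flask) | COc1ccc([C@@H]([BH][C@H]2C[C@H]3C[C@@H]([C@@H]2C)C3(C)C)[C@@H](C)c2ccco2)cc1OC | intermediate
5 | (1S,2R)-1-(3,4-dimethoxyphenyl)-2-(furan-2-yl)propan-1-ol | COc1ccc([C@@H](O)[C@@H](C)c2ccco2)cc1OC | intermediate
6 | trichloroethylene | ClC=C(Cl)Cl | starting material
7 | 2-[(1S,2R)-1-{[(E)-1,2-dichloroethenyl]oxy}-1-(3,4-dimethoxyphenyl)propan-2-yl]furan | COc1ccc([C@@H](O/C(Cl)=C\Cl)[C@@H](C)c2ccco2)cc1OC | intermediate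
8 | 2-[(1S,2R)-1-[(chloroethynyl)oxy]-1-(3,4-dimethoxyphenyl)propan-2-yl]furan (chloroalkynyl ether, formed in the flask) | COc1ccc([C@@H](OC#CCl)[C@@H](C)c2ccco2)cc1OC | intermediate
9 | {[(1S,2R)-1-(3,4-dimethoxyphenyl)-2-(furan-2-yl)propoxy]ethynyl}lithium (lithium acetylide, formed in the flask) | COc1ccc([C@@H](OC#C[Li])[C@@H](C)c2ccco2)cc1OC | intermediate
10 | 2-[(1S,2R)-1-(3,4-dimethoxyphenyl)-1-(ethynyloxy)propan-2-yl]furan | COc1ccc([C@@H](OC#C)[C@@H](C)c2ccco2)cc1OC | intermediate
11 | 6,7-epoxide of (2S,3S)-2-(3,4-dimethoxyphenyl)-3-methyl-2,3,6,7-tetrahydro-1-benzofuran (arene oxide with C3a=C7a and C4=C5, either epoxide face, valence tautomer of the oxepine, formed in the flask) | COc1ccc([C@H]2OC3=C(C=CC4OC34)[C@@H]2C)cc1OC | intermediate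
12 | (2S,3S)-2-(3,4-dimethoxyphenyl)-3-methyl-2,3-dihydro-1-benzofuran-7-ol | COc1ccc([C@H]2Oc3c(O)cccc3[C@@H]2C)cc1OC | intermediate
13 | (2S,3S)-2-(3,4-dimethoxyphenyl)-7-methoxy-3-methyl-2,3-dihydro-1-benzofuran | COc1ccc([C@H]2Oc3c(OC)cccc3[C@@H]2C)cc1OC | intermediate
14 | 2-[(2S,3S)-2-(3,4-dimethoxyphenyl)-7-methoxy-3-methyl-2,3-dihydro-1-benzofuran-5-yl]-4,4,5,5-tetramethyl-1,3,2-dioxaborolane (pinacol boronate, formed in the flask) | COc1ccc([C@H]2Oc3c(OC)cc(B4OC(C)(C)C(C)(C)O4)cc3[C@@H]2C)cc1OC | intermediate
15 | [(2S,3S)-2-(3,4-dimethoxyphenyl)-7-methoxy-3-methyl-2,3-dihydro-1-benzofuran-5-yl]boronic acid | COc1ccc([C@H]2Oc3c(OC)cc(B(O)O)cc3[C@@H]2C)cc1OC | intermediate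
16 | ethyl (S)-lactate | CCOC(=O)[C@H](C)O | starting material
17 | ethyl (2S)-2-[(tert-butyldimethylsilyl)oxy]propanoate | CCOC(=O)[C@H](C)O[Si](C)(C)C(C)(C)C | intermediate
18 | S-phenyl (2S)-2-[(tert-butyldimethylsilyl)oxy]propanethioate | C[C@H](O[Si](C)(C)C(C)(C)C)C(=O)Sc1ccccc1 | intermediate
19 | (2S)-2-[(tert-butyldimethylsilyl)oxy]-1-[(2S,3S)-2-(3,4-dimethoxyphenyl)-7-methoxy-3-methyl-2,3-dihydro-1-benzofuran-5-yl]propan-1-one | COc1ccc([C@H]2Oc3c(OC)cc(C(=O)[C@H](C)O[Si](C)(C)C(C)(C)C)cc3[C@@H]2C)cc1OC | intermediate
20 | (2S)-1-[(2S,3S)-2-(3,4-dimethoxyphenyl)-7-methoxy-3-methyl-2,3-dihydro-1-benzofuran-5-yl]-2-hydroxypropan-1-one | COc1ccc([C@H]2Oc3c(OC)cc(C(=O)[C@H](C)O)cc3[C@@H]2C)cc1OC | intermediate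
21 | (1R,2S)-1-[(2S,3S)-2-(3,4-dimethoxyphenyl)-7-methoxy-3-methyl-2,3-dihydro-1-benzofuran-5-yl]propane-1,2-diol | COc1ccc([C@H]2Oc3c(OC)cc([C@@H](O)[C@H](C)O)cc3[C@@H]2C)cc1OC | target

**Step count**

Total: 12 steps (steps 8 and 9 are a two-step branch to the thioester). Longest linear sequence: 10 steps (steps 1–7 and 10–12).

**Steps most likely to fail, with fallbacks**

Step 5. The gold-activated ynol ether may be consumed before the furan engages: by ionisation of the benzylic C–O bond next to the electron-rich aryl group (fragmentation to a ketene and alkene), by attack of the dimethoxyphenyl ring, or by hydration. In that case ring A would be bought and not built. The fallback sets out from phosphonate 2. Horner–Wadsworth–Emmons olefination (NaH, THF) with 1-[3-methoxy-2-(methoxymethoxy)phenyl]ethan-1-one F1 (from commercial 1-(2-hydroxy-3-methoxyphenyl)ethan-1-one, MOMCl, i-Pr2NEt) should give 1,2-dimethoxy-4-{(E)-2-[3-methoxy-2-(methoxymethoxy)phenyl]prop-1-en-1-yl}benzene F2. Hydroboration with the same IpcBH2 would pass through the isopinocampheyl dialkylborane F3 and, after NaOH/H2O2, give (1S,2S)-1-(3,4-dimethoxyphenyl)-2-[3-methoxy-2-(methoxymethoxy)phenyl]propan-1-ol F4. HCl in methanol removes the MOM group to 2-[(1S,2S)-1-(3,4-dimethoxyphenyl)-1-hydroxypropan-2-yl]-6-methoxyphenol F5, which should close in the same flask through the dimethoxybenzyl cation to the thermodynamically preferred trans-dihydrobenzofuran. This comes back to the route at 13, with C3 fixed by the hydroboration and C2 by the trans preference of the cationic closure.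

Step 4. The terminal secondary alkynyl ether may be lost by retro-ene fragmentation, hydration or oligomerisation during quench, concentration and handling. The fallback sets out from 7 and carries the alkyne terminus in masked form. Acetylide 9 is generated as in step 4 but quenched with Me3SiCl in place of methanol, which should give {[(1S,2R)-1-(3,4-dimethoxyphenyl)-2-(furan-2-yl)propoxy]ethynyl}trimethylsilane F6, a compound that can be chromatographed and stored. Bu4NF in THF at −20 °C, followed by a cold filtration through basic alumina straight into the flask for step 5, comes back to the route at 10 without that compound ever being concentrated.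

Step 2. The chiral borane may discriminate the two faces of this acyclic aryl- and furyl-substituted alkene incompletely or in the opposite sense to the model. The relative configuration is secured by syn addition in any case, so the fallback secures the absolute configuration by resolution; should the sense prove reversed, the borane from (+)-α-pinene is used first. It sets out from alcohol 5 of insufficient enantiomeric purity. Esterification with (S)-2-methoxy-2-phenylacetic acid (DCC, DMAP, CH2Cl2) and chromatographic separation of the diastereomeric esters would give (1S,2R)-1-(3,4-dimethoxyphenyl)-2-(furan-2-yl)propyl (2S)-2-methoxy-2-phenylacetate F7, whose configuration can be read from its NMR shifts. LiOH in THF/MeOH/H2O then comes back to the route at 5 as a single enantiomer.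

**Further compounds**

F1 | step 5 | 1-[3-methoxy-2-(methoxymethoxy)phenyl]ethan-1-one | CC(=O)c1cccc(OC)c1OCOC
F2 | step 5 | 1,2-dimethoxy-4-{(E)-2-[3-methoxy-2-(methoxymethoxy)phenyl]prop-1-en-1-yl}benzene | COc1ccc(/C=C(\C)c2cccc(OC)c2OCOC)cc1OC
F3 | step 5 | [(1S,2R)-1-(3,4-dimethoxyphenyl)-2-[3-methoxy-2-(methoxymethoxy)phenyl]propyl][(1S,2R,3S,5S)-2,6,6-trimethylbicyclo[3.1.1]heptan-3-yl]borane | COc1ccc([C@@H]([BH][C@H]2C[C@H]3C[C@@H]([C@@H]2C)C3(C)C)[C@@H](C)c2cccc(OC)c2OCOC)cc1OC
F4 | step 5 | (1S,2S)-1-(3,4-dimethoxyphenyl)-2-[3-methoxy-2-(methoxymethoxy)phenyl]propan-1-ol | COc1ccc([C@@H](O)[C@@H](C)c2cccc(OC)c2OCOC)cc1OC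
F5 | step 5 | 2-[(1S,2S)-1-(3,4-dimethoxyphenyl)-1-hydroxypropan-2-yl]-6-methoxyphenol | COc1ccc([C@@H](O)[C@@H](C)c2cccc(OC)c2O)cc1OC
F6 | step 4 | {[(1S,2R)-1-(3,4-dimethoxyphenyl)-2-(furan-2-yl)propoxy]ethynyl}trimethylsilane | COc1ccc([C@@H](OC#C[Si](C)(C)C)[C@@H](C)c2ccco2)cc1OC
F7 | step 2 | (1S,2R)-1-(3,4-dimethoxyphenyl)-2-(furan-2-yl)propyl (2S)-2-methoxy-2-phenylacetate | COc1ccc([C@@H](OC(=O)[C@@H](OC)c3ccccc3)[C@@H](C)c2ccco2)cc1OC
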